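**Retrosynthetic overview**

- The strategy rests on the cyclohexene ring: C1 (quaternary, CH3 and styryl arm), C2 (H, aryl) and C3=C4(CH3) are the α-, β-, γ- and δ-carbons of a 4-methylcyclohexa-1,3-diene-1-carbonyl unit. Both stereocentres therefore arise by adding aryl and methyl across the C1=C2 bond of a ready-made ring.
- Coumarin A: the pyranone ring (O1–C2 and C3=C4) is opened to an ortho-hydroxy aldehyde plus a ketenylidene ylide; the formyl group goes back to a MOM-protected phenol.
- Styryl C=C: C1 aldehyde (from the thioester) plus the 8-phosphonomethyl derivative of citropten, which brings coumarin B intact.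
- C2–aryl and C1–CH3: dienyl thioester 9, aryl Grignard reagent 14 and iodomethane 15.
- Ring order: the cyclohexadiene ring is made first (step 2), the benzene ring of coumarin A is attached in step 8, and its pyranone ring is closed last (step 16).

Key step: step 8

Assumption: with the cyclohexene numbered as above, the target is (1R,2R) with the C2 aryl group cis to the C1 styryl arm; the linear dienoate is built by annulation and not from p-toluic acid, because alkaline isomerisation of a 1,4-dihydrobenzoic acid is expected to stop at the cross-conjugated 1,5-diene.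

**Route**

Step 1
Reactants: 1 ethyl (E)-4-bromobut-2-enoate; 2 triphenylphosphine
Product: 3 [(2E)-4-ethoxy-4-oxobut-2-en-1-yl]triphenylphosphonium bromide
Conditions: toluene, rt, 16 h; salt filtered off
Reagents that add atoms: none
Why: SN2 quaternisation of a primary allylic bromide by the phosphine (phosphonium salt formation) should be clean, and the salt precipitates.

Step 2
Reactants: 3 [(2E)-4-ethoxy-4-oxobut-2-en-1-yl]triphenylphosphonium bromide; 4 but-3-en-2-one (methyl vinyl ketone)
Product: 6 ethyl 4-methylcyclohexa-1,3-diene-1-carboxylate, via allylic phosphorane 5 (not isolated)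
Conditions: NaH, THF, 0 °C; then 4 added slowly, 0 → 65 °C
Reagents that add atoms: none
Why: Michael addition of the ester-stabilised allylic ylide through its carbon next to the ester, proton shift back to a P-ylide and intramolecular Wittig reaction with the methyl ketone (Michael–Wittig cyclohexadiene annulation) close the six-membered ring and place the ester on C1 and the methyl on C4 of a linear 1,3-diene without any isomerisation step.

Step 3
Reactants: 6 ethyl 4-methylcyclohexa-1,3-diene-1-carboxylate
Product: 7 4-methylcyclohexa-1,3-diene-1-carboxylic acid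
Conditions: LiOH, THF/H2O, rt, under argon; then 1 M HCl, 0 °C
Reagents that add atoms: water, O
Why: Saponification of an ester whose diene is already the thermodynamic isomer, so base cannot move the double bonds; air is kept out to avoid aromatisation.

Step 4
Reactants: 7 4-methylcyclohexa-1,3-diene-1-carboxylic acid; 8 ethanethiol
Product: 9 S-ethyl 4-methylcyclohexa-1,3-diene-1-carbothioate
Conditions: DCC, DMAP (cat.), CH2Cl2, 0 °C → rt
Reagents that add atoms: none
Why: Steglich thioesterification via the O-acylisourea is the standard mild route to unsaturated S-ethyl thioesters and avoids free thiolate that could add in conjugate fashion.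

Step 5
Reactants: 10 3,5-dimethoxyphenol
Product: 11 1,3-dimethoxy-5-(methoxymethoxy)benzene
Conditions: NaH, THF/DMF, 0 °C; MOMCl, 0 °C → rt
Reagents that add atoms: chloromethyl methyl ether, COCCl
Why: O-alkylation of the sodium phenoxide (Williamson-type MOM protection) gives a group that survives aryl-metal chemistry and directs the next metalation.

Step 6
Reactants: 11 1,3-dimethoxy-5-(methoxymethoxy)benzene
Product: 13 2-bromo-1,5-dimethoxy-3-(methoxymethoxy)benzene, via aryllithium 12 (not isolated)
Conditions: n-BuLi, THF, 0 °C, 1 h; then BrCH2CH2Br, −78 °C → rt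
Reagents that add atoms: 1,2-dibromoethane, BrCCBr
Why: Directed ortho-metalation: the chelating OMOM group, helped by the neighbouring methoxy group, should steer lithiation to the carbon between them and not to the one between two methoxy groups, and bromine transfer gives a bromide that can be purified free of any regioisomer.

Step 7
Reactants: 13 2-bromo-1,5-dimethoxy-3-(methoxymethoxy)benzene
Product: 14 [2,4-dimethoxy-6-(methoxymethoxy)phenyl]magnesium bromide
Conditions: Mg turnings (I2-activated), Et2O, reflux; solution titrated and used directly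
Reagents that add atoms: magnesium, [Mg]
Why: Insertion of magnesium into the aryl C–Br bond (Grignard formation) gives a lithium-salt-free reagent in ether, the medium in which copper-catalysed conjugate additions of Grignard reagents are run.

Step 8
Reactants: 9 S-ethyl 4-methylcyclohexa-1,3-diene-1-carbothioate; 14 [2,4-dimethoxy-6-(methoxymethoxy)phenyl]magnesium bromide; 15 iodomethane
Product: 17 S-ethyl (1S,2S)-2-[2,4-dimethoxy-6-(methoxymethoxy)phenyl]-1,4-dimethylcyclohex-3-ene-1-carbothioate, via magnesium enolate 16 (not isolated)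
Conditions: CuI (5 mol %), (R)-Tol-BINAP (6 mol %; antipode if a first screen shows the opposite sense), t-BuOMe, −75 °C, 14 (1.3 equiv in Et2O) added over 2 h; then 15 (5 equiv), DMPU, −75 → −20 °C
Reagents that add atoms: none
Why: Proposed new method: the CuI–diphosphine complex is transmetallated by 14 to a chiral aryl cuprate that binds the C1=C2 bond of 9 and, through a σ-bonded trivalent-copper intermediate and reductive elimination, puts the aryl group on the β-carbon C2 and leaves the bromomagnesium thioester enolate 16, which DMPU-activated iodomethane then alkylates at C1. The closest known reaction type is the copper/diphosphine-catalysed asymmetric conjugate addition of Grignard reagents to α,β-unsaturated thioesters with trapping of the magnesium enolate by an electrophile; it has not been shown for a di-ortho-substituted aryl Grignard reagent or for a cyclic dienyl thioester. No ring is closed, because the six-membered ring comes intact from 9 and the C3=C4 bond stays where the diene had it. C2 is set by the ligand (catalyst control of the face of the C1=C2 bond), and C1 by the substrate: allylic strain in the exocyclic enolate turns the C2 aryl group pseudoaxial, so iodomethane enters from the opposite face and the methyl group ends trans to aryl, the thioester cis. The step needs 1,4- over 1,6- and 1,2-addition: the methyl-bearing, fully substituted δ-carbon C4 blocks 1,6-transfer of the bulky aryl group, and the soft copper nucleophile at −75 °C spares the thioester carbonyl. C-methylation without loss of the enolate is secured by the soft electrophile and by staying below −20 °C, where thioester enolates should not yet expel thiolate to give ketenes.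

Step 9
Reactants: 17 S-ethyl (1S,2S)-2-[2,4-dimethoxy-6-(methoxymethoxy)phenyl]-1,4-dimethylcyclohex-3-ene-1-carbothioate
Product: 18 (1S,2S)-2-[2,4-dimethoxy-6-(methoxymethoxy)phenyl]-1,4-dimethylcyclohex-3-ene-1-carbaldehyde
Conditions: Et3SiH, 10% Pd/C, acetone, rt
Reagents that add atoms: none
Why: Fukuyama reduction (acyl–palladium formation and hydride transfer from the silane) stops at the aldehyde, leaves the trisubstituted alkene and the MOM ether alone, and the aldehyde has no α-hydrogen, so C1 cannot epimerise.

Step 10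
Reactants: 19 5,7-dimethoxy-2H-chromen-2-one (citropten)
Product: 20 5,7-dimethoxy-2-oxo-2H-chromene-8-carbaldehyde
Conditions: Cl2CHOMe, TiCl4, CH2Cl2, 0 °C → rt; then H2O
Reagents that add atoms: dichloromethyl methyl ether, COC(Cl)Cl; water, O
Why: Rieche formylation (electrophilic aromatic substitution) should go to C8, which is para to the 5-methoxy group and flanked only by OMe and the ring oxygen, whereas C6 lies between two methoxy groups and is para only to the weakly donating lactone oxygen.

Step 11
Reactants: 20 5,7-dimethoxy-2-oxo-2H-chromene-8-carbaldehyde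
Product: 21 8-(hydroxymethyl)-5,7-dimethoxy-2H-chromen-2-one
Conditions: NaBH4, THF/MeOH, 0 °C, short reaction time
Reagents that add atoms: none
Why: Borohydride reduction of the aryl aldehyde is much faster at 0 °C than attack on the lactone or its conjugated C3=C4 bond.

Step 12
Reactants: 21 8-(hydroxymethyl)-5,7-dimethoxy-2H-chromen-2-one
Product: 22 diethyl [(5,7-dimethoxy-2-oxo-2H-chromen-8-yl)methyl]phosphonate
Conditions: P(OEt)3, ZnI2, toluene, 110 °C
Reagents that add atoms: triethyl phosphite, CCOP(OCC)OCC
Why: ZnI2-promoted direct conversion of an electron-rich benzylic alcohol into its diethyl phosphonate (an Arbuzov-type reaction in one flask) avoids isolating the labile benzylic halide.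

Step 13
Reactants: 18 (1S,2S)-2-[2,4-dimethoxy-6-(methoxymethoxy)phenyl]-1,4-dimethylcyclohex-3-ene-1-carbaldehyde; 22 diethyl [(5,7-dimethoxy-2-oxo-2H-chromen-8-yl)methyl]phosphonate
Product: 23 8-[(E)-2-{(1R,2R)-2-[2,4-dimethoxy-6-(methoxymethoxy)phenyl]-1,4-dimethylcyclohex-3-en-1-yl}ethenyl]-5,7-dimethoxy-2H-chromen-2-one
Conditions: KN(SiMe3)2, THF, −78 °C; then 18, −78 °C → rt (40 °C if needed)
Reagents that add atoms: none
Why: Horner–Wadsworth–Emmons olefination of a non-enolisable aldehyde with a benzylic phosphonate anion gives the E-styrene under thermodynamic control of the oxaphosphetane, and the hindered non-nucleophilic amide base spares the lactone; the stereocentres are untouched and only their CIP descriptors change.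

Step 14
Reactants: 23 8-[(E)-2-{(1R,2R)-2-[2,4-dimethoxy-6-(methoxymethoxy)phenyl]-1,4-dimethylcyclohex-3-en-1-yl}ethenyl]-5,7-dimethoxy-2H-chromen-2-one
Product: 24 8-[(E)-2-{(1R,2R)-2-(2-hydroxy-4,6-dimethoxyphenyl)-1,4-dimethylcyclohex-3-en-1-yl}ethenyl]-5,7-dimethoxy-2H-chromen-2-one
Conditions: ZnBr2, n-PrSH, CH2Cl2, 0 °C, about 10 min
Reagents that add atoms: none
Why: Lewis acid-assisted transfer of the methoxymethyl group to the thiol removes a phenolic MOM ether within minutes without protic acid, so the freed phenol should not cyclise onto the C3=C4 bond as it could under HCl or TsOH.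

Step 15
Reactants: 24 8-[(E)-2-{(1R,2R)-2-(2-hydroxy-4,6-dimethoxyphenyl)-1,4-dimethylcyclohex-3-en-1-yl}ethenyl]-5,7-dimethoxy-2H-chromen-2-one
Product: 25 3-{(1R,6R)-6-[(E)-2-(5,7-dimethoxy-2-oxo-2H-chromen-8-yl)ethenyl]-3,6-dimethylcyclohex-2-en-1-yl}-2-hydroxy-4,6-dimethoxybenzaldehyde
Conditions: MgCl2, Et3N, (CH2O)n, MeCN, 80 °C
Reagents that add atoms: paraformaldehyde (as formaldehyde), C=O
Why: Casnati–Skattebøl ortho-formylation: the magnesium phenoxide delivers formaldehyde only to the free ortho carbon between OH and OMe, and a second formaldehyde takes up hydride, so the para carbon between the two methoxy groups is not reached and no acid touches the alkenes.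

Step 16
Reactants: 25 3-{(1R,6R)-6-[(E)-2-(5,7-dimethoxy-2-oxo-2H-chromen-8-yl)ethenyl]-3,6-dimethylcyclohex-2-en-1-yl}-2-hydroxy-4,6-dimethoxybenzaldehyde
Product: 27 8-[(E)-2-[(1R,2R)-2-(5,7-dimethoxy-2-oxo-2H-chromen-8-yl)-1,4-dimethylcyclohex-3-en-1-yl]ethenyl]-5,7-dimethoxy-2H-chromen-2-one, via aryl ester ylide 26 (not isolated)
Conditions: Ph3P=C=C=O, toluene, 90 °C
Reagents that add atoms: (triphenylphosphoranylidene)ketene, O=C=C=P(c1ccccc1)(c1ccccc1)c1ccccc1
Why: The ketenylidene ylide adds the phenol O–H to give acyl ylide 26, whose intramolecular Wittig reaction with the ortho formyl group closes the pyranone ring with the cis C3=C4 bond enforced by the ring, at a temperature well below that at which the 4-vinylcyclohexene unit could undergo Cope rearrangement.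

**Compound list**

1 | ethyl (E)-4-bromobut-2-enoate | CCOC(=O)/C=C/CBr | starting material
2 | triphenylphosphine | c1ccc(cc1)P(c1ccccc1)c1ccccc1 | starting material
3 | [(2E)-4-ethoxy-4-oxobut-2-en-1-yl]triphenylphosphonium bromide | CCOC(=O)/C=C/C[P+](c1ccccc1)(c1ccccc1)c1ccccc1.[Br-] | intermediate
4 | but-3-en-2-one (methyl vinyl ketone) | CC(=O)C=C | starting material
5 | ethyl (2E)-4-(triphenylphosphoranylidene)but-2-enoate | CCOC(=O)/C=C/C=P(c1ccccc1)(c1ccccc1)c1ccccc1 | intermediate
6 | ethyl 4-methylcyclohexa-1,3-diene-1-carboxylate | CCOC(=O)C1=CC=C(C)CC1 | intermediate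
7 | 4-methylcyclohexa-1,3-diene-1-carboxylic acid | CC1=CC=C(CC1)C(=O)O | intermediate
8 | ethanethiol | CCS | starting material
9 | S-ethyl 4-methylcyclohexa-1,3-diene-1-carbothioate | CCSC(=O)C1=CC=C(C)CC1 | intermediate
10 | 3,5-dimethoxyphenol | COc1cc(O)cc(OC)c1 | starting material
11 | 1,3-dimethoxy-5-(methoxymethoxy)benzene | COCOc1cc(OC)cc(OC)c1 | intermediate
12 | [2,4-dimethoxy-6-(methoxymethoxy)phenyl]lithium | COCOc1cc(OC)cc(OC)c1[Li] | intermediate
13 | 2-bromo-1,5-dimethoxy-3-(methoxymethoxy)benzene | COCOc1cc(OC)cc(OC)c1Br | intermediate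
14 | [2,4-dimethoxy-6-(methoxymethoxy)phenyl]magnesium bromide | COCOc1cc(OC)cc(OC)c1[Mg]Br | intermediate
15 | iodomethane | CI | starting material
16 | bromomagnesium (ethylsulfanyl){(2S)-2-[2,4-dimethoxy-6-(methoxymethoxy)phenyl]-4-methylcyclohex-3-en-1-ylidene}methanolate (enolate geometry not specified) | CCSC(O[Mg]Br)=C1CCC(C)=C[C@H]1c1c(OCOC)cc(OC)cc1OC | intermediate
17 | S-ethyl (1S,2S)-2-[2,4-dimethoxy-6-(methoxymethoxy)phenyl]-1,4-dimethylcyclohex-3-ene-1-carbothioate (aryl cis to thioester, trans to the C1 methyl) | CCSC(=O)[C@@]1(C)CCC(C)=C[C@H]1c1c(OCOC)cc(OC)cc1OC | intermediate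
18 | (1S,2S)-2-[2,4-dimethoxy-6-(methoxymethoxy)phenyl]-1,4-dimethylcyclohex-3-ene-1-carbaldehyde (aryl cis to CHO) | O=C[C@@]1(C)CCC(C)=C[C@H]1c1c(OCOC)cc(OC)cc1OC | intermediate
19 | 5,7-dimethoxy-2H-chromen-2-one (citropten) | COc1cc(OC)c2ccc(=O)oc2c1 | starting material
20 | 5,7-dimethoxy-2-oxo-2H-chromene-8-carbaldehyde | COc1cc(OC)c2ccc(=O)oc2c1C=O | intermediate
21 | 8-(hydroxymethyl)-5,7-dimethoxy-2H-chromen-2-one | COc1cc(OC)c2ccc(=O)oc2c1CO | intermediate
22 | diethyl [(5,7-dimethoxy-2-oxo-2H-chromen-8-yl)methyl]phosphonate | CCOP(=O)(OCC)Cc1c(OC)cc(OC)c2ccc(=O)oc12 | intermediate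
23 | 8-[(E)-2-{(1R,2R)-2-[2,4-dimethoxy-6-(methoxymethoxy)phenyl]-1,4-dimethylcyclohex-3-en-1-yl}ethenyl]-5,7-dimethoxy-2H-chromen-2-one | COc1cc(OC)c2ccc(=O)oc2c1/C=C/[C@@]1(C)CCC(C)=C[C@H]1c1c(OCOC)cc(OC)cc1OC | intermediate
24 | 8-[(E)-2-{(1R,2R)-2-(2-hydroxy-4,6-dimethoxyphenyl)-1,4-dimethylcyclohex-3-en-1-yl}ethenyl]-5,7-dimethoxy-2H-chromen-2-one | COc1cc(OC)c2ccc(=O)oc2c1/C=C/[C@@]1(C)CCC(C)=C[C@H]1c1c(O)cc(OC)cc1OC | intermediate
25 | 3-{(1R,6R)-6-[(E)-2-(5,7-dimethoxy-2-oxo-2H-chromen-8-yl)ethenyl]-3,6-dimethylcyclohex-2-en-1-yl}-2-hydroxy-4,6-dimethoxybenzaldehyde | COc1cc(OC)c2ccc(=O)oc2c1/C=C/[C@@]1(C)CCC(C)=C[C@H]1c1c(O)c(C=O)c(OC)cc1OC | intermediate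
26 | 6-{(1R,6R)-6-[(E)-2-(5,7-dimethoxy-2-oxo-2H-chromen-8-yl)ethenyl]-3,6-dimethylcyclohex-2-en-1-yl}-2-formyl-3,5-dimethoxyphenyl (triphenylphosphoranylidene)acetate | COc1cc(OC)c2ccc(=O)oc2c1/C=C/[C@@]1(C)CCC(C)=C[C@H]1c1c(OC(=O)C=P(c2ccccc2)(c2ccccc2)c2ccccc2)c(C=O)c(OC)cc1OC | intermediate
27 | 8-[(E)-2-[(1R,2R)-2-(5,7-dimethoxy-2-oxo-2H-chromen-8-yl)-1,4-dimethylcyclohex-3-en-1-yl]ethenyl]-5,7-dimethoxy-2H-chromen-2-one (CNP0164660.2) | COc1cc(OC)c2ccc(=O)oc2c1/C=C/[C@@]1(C)CCC(C)=C[C@H]1c1c(OC)cc(OC)c2ccc(=O)oc12 | target

**Count and risks**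

Total step count: 16. Longest linear sequence: 10 steps (steps 1–4, 8, 9, 13–16).

Steps most likely to fail:

1. Step 8 (bears the label). The bulky di-ortho-substituted aryl group may transfer slowly, so that uncatalysed 1,2-addition or 1,6-addition competes. Facial discrimination at C2 may be poor. Methylation of the magnesium enolate may lag behind protonation or ketene formation. The fallback uses known chemistry only, sets out from 11 and returns to the route at 18. Lithiation of 11 as in step 6 and quenching with DMF would give 2,4-dimethoxy-6-(methoxymethoxy)benzaldehyde F1. Claisen–Schmidt condensation with acetone (aq. NaOH) would give (E)-4-[2,4-dimethoxy-6-(methoxymethoxy)phenyl]but-3-en-2-one F2. Wittig methylenation (Ph3P=CH2, THF) would give 2-[(1E)-3-methylbuta-1,3-dien-1-yl]-1,5-dimethoxy-3-(methoxymethoxy)benzene F3. An enantioselective Diels–Alder reaction of F3 with methacrolein under a chiral oxazaborolidinium Lewis acid (triflimide-activated o-tolyl oxazaborolidine from diphenylprolinol, CH2Cl2, −78 °C) should then give 18 directly. The 1-aryl and 3-methyl groups of the diene both direct the formyl-bearing carbon next to the aryl-bearing carbon, the endo transition state puts CHO cis to aryl, and the catalyst enantiomer selects the face. The route continues with step 13.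

2. Step 13. Addition of the hindered benzylic phosphonate anion to the neopentyl-type aldehyde may be slow, and the base may then open or add to the lactone instead. The fallback sets out from 18 and returns at 23. Wittig methylenation of 18 (Ph3PCH3Br, KOC(CH3)3, THF) would give 2-[(1R,6R)-6-ethenyl-3,6-dimethylcyclohex-2-en-1-yl]-1,5-dimethoxy-3-(methoxymethoxy)benzene F4. Iodination of 19 (N-iodosuccinimide, CF3CO2H, MeCN) would give 8-iodo-5,7-dimethoxy-2H-chromen-2-one F5. A Heck reaction of F4 with F5 (Pd(OAc)2, P(o-tol)3, Et3N, DMF, 90 °C) arylates the terminal carbon of the vinyl group, which has no allylic hydrogen on the quaternary side, and should give the E-styrene 23.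

3. Step 15. Formylation of the crowded magnesium phenoxide may stall, or it may stop at hydroxymethyl or methoxymethyl by-products. The fallback sets out from 24 and returns at 27, replacing steps 15 and 16. Acylation of the phenol with propiolic acid (DCC, CH2Cl2, 0 °C) would give 2-{(1R,6R)-6-[(E)-2-(5,7-dimethoxy-2-oxo-2H-chromen-8-yl)ethenyl]-3,6-dimethylcyclohex-2-en-1-yl}-3,5-dimethoxyphenyl prop-2-ynoate F6. Intramolecular hydroarylation of the alkyne by the only free ortho carbon (Ph3PAuCl/AgOTf, a cationic monovalent gold catalyst, CH2Cl2, rt) should then close the pyranone ring and give 27.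

Further compounds
F1 | step 8 | 2,4-dimethoxy-6-(methoxymethoxy)benzaldehyde | COCOc1cc(OC)cc(OC)c1C=O
F2 | step 8 | (E)-4-[2,4-dimethoxy-6-(methoxymethoxy)phenyl]but-3-en-2-one | CC(=O)/C=C/c1c(OC)cc(OC)cc1OCOC
F3 | step 8 | 2-[(1E)-3-methylbuta-1,3-dien-1-yl]-1,5-dimethoxy-3-(methoxymethoxy)benzene | CC(=C)/C=C/c1c(OC)cc(OC)cc1OCOC
F4 | step 13 | 2-[(1R,6R)-6-ethenyl-3,6-dimethylcyclohex-2-en-1-yl]-1,5-dimethoxy-3-(methoxymethoxy)benzene | C=C[C@@]1(C)CCC(C)=C[C@H]1c1c(OCOC)cc(OC)cc1OC
F5 | step 13 | 8-iodo-5,7-dimethoxy-2H-chromen-2-one | COc1cc(OC)c2ccc(=O)oc2c1I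
F6 | step 15 | 2-{(1R,6R)-6-[(E)-2-(5,7-dimethoxy-2-oxo-2H-chromen-8-yl)ethenyl]-3,6-dimethylcyclohex-2-en-1-yl}-3,5-dimethoxyphenyl prop-2-ynoate | COc1cc(OC)c2ccc(=O)oc2c1/C=C/[C@@]1(C)CCC(C)=C[C@H]1c1c(OC(=O)C#C)cc(OC)cc1OC
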